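**Plan**

Rings: A = upper benzo ring, B = methoxycatechol ring, C = upper pyran, D = central arene, E = lower pyran, F = lower benzo ring.
Retrosynthesis: after removal of six benzyl groups, ring C is cut at C4–C4a (cationic Friedel–Crafts closure onto ring A) and ring E at O1–C2 (Mitsunobu). Both bonds from ring D to upper C4 and lower C3 are then cut in one aryne insertion, and the remaining ketoester is cut at C(α)–C(=O) (decarboxylative Claisen) and at the ring-A ether oxygen (oxa-Michael).
Enabling feature: on ring D the carbons carrying upper C4 and lower C3 are neighbours, the OMe sits on the carbon next to the C4-bearing one and the OH para to it. This is the pattern produced when a 3-methoxy-5-oxyaryne inserts into the C(α)–C(=O) bond of a β-ketoester, with the acyl carbon ending next to OMe.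
Forward: aryne precursor 4 (2 steps), ring-B/ring-A acid 12 (5 steps) and ring-F malonic half ester 18 (3 steps) are made separately; 12 and 18 give ketoester 21; the insertion gives 23 with the full carbon skeleton; ring E is closed, then ring C, then the benzyl groups are removed.
Stereochemistry: upper C3 comes from a dynamic kinetic transfer hydrogenation of the ketone (catalyst control), lower C3 from a dynamic kinetic hydrogenation of the derived α-aryl lactone (catalyst control), and upper C4 from the trans-selective cationic ring closure (relay from C3).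

Key step: step 12

Assumption: the sense of induction of the chiral catalyst in step 13 is taken from the usual models for this catalyst family; if that reduction runs in the opposite sense, the mirror-image ligand is used. The enantiomer of the chiral ligand in step 14 is chosen so that lower C3 is set as (R).

**Route**

Step 1
Reactants: 1 3-methoxy-2-(trimethylsilyl)phenyl trifluoromethanesulfonate
Product: 3 5-hydroxy-3-methoxy-2-(trimethylsilyl)phenyl trifluoromethanesulfonate, via arylboronate 2 (not isolated)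
Conditions: [Ir(OMe)(cod)]2 (1.5 mol%), 4,4'-di-tert-butyl-2,2'-bipyridine, B2pin2 (1 equiv), THF, 65 °C; evaporate; Oxone (2KHSO5·KHSO4·K2SO4), acetone/H2O, rt, short contact
Reagents that add atoms: potassium peroxymonosulfate (KHSO5), [K+].[O-]S(=O)(=O)OO
Why: Iridium-catalysed C–H borylation is sterically governed and H-5 is the only ring hydrogen of 1 without an ortho substituent, so the boryl group and, after oxidation of the C–B bond, the hydroxyl group enter meta to both OMe and OTf while the silyl triflate pair stays intact.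

Step 2
Reactants: 3 5-hydroxy-3-methoxy-2-(trimethylsilyl)phenyl trifluoromethanesulfonate
Product: 4 5-(benzyloxy)-3-methoxy-2-(trimethylsilyl)phenyl trifluoromethanesulfonate
Conditions: BnBr, K2CO3, acetone, rt
Reagents that add atoms: benzyl bromide, BrCc1ccccc1
Why: Williamson etherification of the phenoxide; carbonate without fluoride is too weak to trigger aryne formation at room temperature.

Step 3
Reactants: 5 2,3-dihydroxy-4-methoxybenzaldehyde
Product: 6 2,3-bis(benzyloxy)-4-methoxybenzaldehyde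
Conditions: BnBr (2.4 equiv), K2CO3, DMF, 60 °C
Reagents that add atoms: benzyl bromide, BrCc1ccccc1
Why: Williamson etherification of both catechol hydroxyls, leaving the aldehyde untouched.

Step 4
Reactants: 6 2,3-bis(benzyloxy)-4-methoxybenzaldehyde
Product: 8 methyl [2,3-bis(benzyloxy)-4-methoxyphenyl]acetate, via ketene dithioacetal S-oxide 7 (not isolated)
Conditions: MeS(O)CH2SMe, BnMe3NOH (cat.), THF, reflux; evaporate; HCl, MeOH, rt to 40 °C
Reagents that add atoms: methyl (methylsulfinyl)methyl sulfide, CSCS(C)=O; methanol, CO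
Why: Knoevenagel-type condensation of the aldehyde with the sulfoxide-stabilised carbanion gives the ketene dithioacetal S-oxide, whose acid alcoholysis (Pummerer-type oxygen transfer) delivers the one-carbon-homologated arylacetic ester.

Step 5
Reactants: 8 methyl [2,3-bis(benzyloxy)-4-methoxyphenyl]acetate
Product: 9 methyl 2-[2,3-bis(benzyloxy)-4-methoxyphenyl]prop-2-enoate
Conditions: paraformaldehyde, K2CO3, Bu4NI (cat.), toluene, 80 °C
Reagents that add atoms: formaldehyde (as paraformaldehyde), C=O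
Why: Aldol condensation of the arylacetate enolate with formaldehyde (hydroxymethylation, then E1cB dehydration) is the standard entry to 2-arylacrylates.

Step 6
Reactants: 9 methyl 2-[2,3-bis(benzyloxy)-4-methoxyphenyl]prop-2-enoate; 10 3-(benzyloxy)phenol
Product: 11 methyl 2-[2,3-bis(benzyloxy)-4-methoxyphenyl]-3-[3-(benzyloxy)phenoxy]propanoate (racemic)
Conditions: Cs2CO3 (0.2 equiv), MeCN, rt
Reagents that add atoms: none
Why: Oxa-Michael addition of the phenoxide to the 2-arylacrylate forms the aryl ether that becomes O1–C2 of ring C; the α-carbon is formed racemic and is meant to stay epimerisable.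

Step 7
Reactants: 11 methyl 2-[2,3-bis(benzyloxy)-4-methoxyphenyl]-3-[3-(benzyloxy)phenoxy]propanoate
Product: 12 2-[2,3-bis(benzyloxy)-4-methoxyphenyl]-3-[3-(benzyloxy)phenoxy]propanoic acid (racemic)
Conditions: Me3SnOH (5 equiv), ClCH2CH2Cl, 80 °C; dilute aq. HCl wash
Reagents that add atoms: trimethyltin hydroxide, C[Sn](C)(C)O
Why: Ester cleavage by acyl substitution with Me3SnOH runs under nearly neutral conditions and so avoids the E1cB loss of phenoxide that aqueous hydroxide would invite in this β-aryloxy α-aryl ester.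

Step 8
Reactants: 13 4-(benzyloxy)-2-hydroxybenzaldehyde
Product: 14 2-(allyloxy)-4-(benzyloxy)benzaldehyde
Conditions: allyl bromide, K2CO3, DMF, 50 °C
Reagents that add atoms: allyl bromide, C=CCBr
Why: Williamson etherification; the allyl ether withstands the later Grignard base, fluoride, transfer hydrogenation and alkoxide, and can be removed without acid.

Step 9
Reactants: 14 2-(allyloxy)-4-(benzyloxy)benzaldehyde; 15 Meldrum's acid (2,2-dimethyl-1,3-dioxane-4,6-dione)
Product: 17 5-[2-(allyloxy)-4-(benzyloxy)benzyl]-2,2-dimethyl-1,3-dioxane-4,6-dione, via arylidene Meldrum's acid 16 (not isolated)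
Conditions: Hantzsch ester (1 equiv), L-proline (20 mol%), EtOH, rt
Reagents that add atoms: none
Why: Proline-catalysed Knoevenagel condensation gives the arylidene, which is reduced in the flask by conjugate hydride transfer from the Hantzsch ester (three-component reductive alkylation), leaving the benzyl and allyl groups untouched.

Step 10
Reactants: 17 5-[2-(allyloxy)-4-(benzyloxy)benzyl]-2,2-dimethyl-1,3-dioxane-4,6-dione
Product: 18 2-[2-(allyloxy)-4-(benzyloxy)benzyl]-3-methoxy-3-oxopropanoic acid (racemic)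
Conditions: MeOH, reflux
Reagents that add atoms: methanol, CO
Why: Methanolysis of the Meldrum's acid ring (acyl substitution with loss of acetone) gives the malonic half ester.

Step 11
Reactants: 12 2-[2,3-bis(benzyloxy)-4-methoxyphenyl]-3-[3-(benzyloxy)phenoxy]propanoic acid; 18 2-[2-(allyloxy)-4-(benzyloxy)benzyl]-3-methoxy-3-oxopropanoic acid
Product: 21 methyl 2-[2-(allyloxy)-4-(benzyloxy)benzyl]-4-[2,3-bis(benzyloxy)-4-methoxyphenyl]-5-[3-(benzyloxy)phenoxy]-3-oxopentanoate (mixture of stereoisomers), via acyl imidazolide 19 (not isolated), via acylmalonic half ester 20 (not isolated)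
Conditions: 12, CDI, THF, rt; separately 18 (1.5 equiv), iPrMgCl (3 equiv), THF, 0 °C to rt; combine, rt to 40 °C; 1 M HCl work-up
Reagents that add atoms: none
Why: Decarboxylative Claisen condensation, in which the chelated enolate of the half ester formed with iPrMgCl (far less basic than a lithium ester enolate) C-acylates the imidazolide without eliminating the β-aryloxy group and the acylmalonic acid then loses CO2; both stereocentres form unselectively and are epimerisable.

Step 12
Reactants: 4 5-(benzyloxy)-3-methoxy-2-(trimethylsilyl)phenyl trifluoromethanesulfonate; 21 methyl 2-[2-(allyloxy)-4-(benzyloxy)benzyl]-4-[2,3-bis(benzyloxy)-4-methoxyphenyl]-5-[3-(benzyloxy)phenoxy]-3-oxopentanoate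
Product: 23 methyl 3-[2-(allyloxy)-4-(benzyloxy)phenyl]-2-[5-(benzyloxy)-2-{2-[2,3-bis(benzyloxy)-4-methoxyphenyl]-3-[3-(benzyloxy)phenoxy]propanoyl}-3-methoxyphenyl]propanoate (mixture of stereoisomers), via aryne 22 (not isolated)
Conditions: CsF (3 equiv), MeCN, 80 °C; 4 (1.3 equiv) added in portions
Reagents that add atoms: none
Why: Fluoride attacks silicon and triflate leaves to give aryne 22; the enolate of 21 (Cs+ counter-ion) adds through its α-carbon to the aryne carbon remote from the methoxy group, the aryl anion formed next to OMe closes onto the ketone to a benzocyclobutenoxide, and fragmentation of that four-membered ring passes the acyl group to the arene and leaves an α-aryl ester enolate that is protonated. The closest known reaction is the fluoride-induced acyl-alkylation of arynes with β-ketoesters, which accepts α-substituted ketoesters and is regioselective for 3-methoxyarynes. No ring of the target closes; the only ring formed is the transient cyclobutene, by 4-exo-trig attack of the aryl anion on the carbonyl. The new stereocentre (lower C3) is formed without control and, like the ketone α-carbon (upper C3), remains epimerisable for steps 13 and 14. The selectivity needed is regiochemical: the methoxy group polarises and distorts the strained triple bond so that the carbon meta to it is the electrophilic site (the benzyloxy group, meta to that carbon, has a minor influence), and C- over O-arylation follows from the soft enolate carbon. Two congested aryl–carbon bonds of ring D are thereby made at once while the reacting arene is still a small, unencumbered aryne.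

Step 13
Reactants: 23 methyl 3-[2-(allyloxy)-4-(benzyloxy)phenyl]-2-[5-(benzyloxy)-2-{2-[2,3-bis(benzyloxy)-4-methoxyphenyl]-3-[3-(benzyloxy)phenoxy]propanoyl}-3-methoxyphenyl]propanoate
Product: 25 (1S)-4-[2-(allyloxy)-4-(benzyloxy)benzyl]-6-(benzyloxy)-1-{(1R)-1-[2,3-bis(benzyloxy)-4-methoxyphenyl]-2-[3-(benzyloxy)phenoxy]ethyl}-8-methoxyisochroman-3-one (C4 epimers), via hydroxy ester 24 (not isolated)
Conditions: RuCl[(S,S)-TsDPEN](p-cymene) (5 mol%), HCO2H/Et3N (5:2), DMF, 40 °C; then DBU (0.2 equiv), toluene, 50 °C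
Reagents that add atoms: none
Why: Noyori-type asymmetric transfer hydrogenation with dynamic kinetic resolution, in which upper C3 (α to the ketone and benzylic to ring B) epimerises through the enol while the (S,S)-catalyst reduces the Felkin–Anh-matched (3R)-ketone to the (4S)-carbinol, which then lactonises onto the neighbouring ester; the lactone α-carbon (lower C3) stays an epimeric pair.

Step 14
Reactants: 25 (1S)-4-[2-(allyloxy)-4-(benzyloxy)benzyl]-6-(benzyloxy)-1-{(1R)-1-[2,3-bis(benzyloxy)-4-methoxyphenyl]-2-[3-(benzyloxy)phenoxy]ethyl}-8-methoxyisochroman-3-one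
Product: 26 (2R)-3-[2-(allyloxy)-4-(benzyloxy)phenyl]-2-[5-(benzyloxy)-2-{(1S,2R)-2-[2,3-bis(benzyloxy)-4-methoxyphenyl]-3-[3-(benzyloxy)phenoxy]-1-hydroxypropyl}-3-methoxyphenyl]propan-1-ol
Conditions: [Ir(cod)Cl]2 (0.5 mol%), SpiroPAP (1.1 mol%) of the enantiomeric series that gives the drawn configuration at lower C3, KOtBu (0.5 equiv), n-PrOH/toluene, H2 (20 atm), rt
Reagents that add atoms: none
Why: Asymmetric hydrogenation of a racemising α-aryl lactone to the chiral diol (dynamic kinetic resolution), in which KOtBu equilibrates the benzylic lactone α-carbon and the chiral Ir catalyst reduces the (R)-epimer preferentially, so lower C3 is set under catalyst control and is no longer epimerisable afterwards.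

Step 15
Reactants: 26 (2R)-3-[2-(allyloxy)-4-(benzyloxy)phenyl]-2-[5-(benzyloxy)-2-{(1S,2R)-2-[2,3-bis(benzyloxy)-4-methoxyphenyl]-3-[3-(benzyloxy)phenoxy]-1-hydroxypropyl}-3-methoxyphenyl]propan-1-ol
Product: 27 5-(benzyloxy)-2-{(2R)-2-[5-(benzyloxy)-2-{(1S,2R)-2-[2,3-bis(benzyloxy)-4-methoxyphenyl]-3-[3-(benzyloxy)phenoxy]-1-hydroxypropyl}-3-methoxyphenyl]-3-hydroxypropyl}phenol
Conditions: Pd(PPh3)4 (5 mol%), morpholine (5 equiv), THF, rt
Reagents that add atoms: none
Why: Tsuji–Trost deallylation, in which zerovalent palladium ionises the allyl aryl ether to a π-allyl complex that morpholine traps, freeing the ring-F phenol under neutral conditions that spare the benzyl ethers and the acid-sensitive benzylic alcohol.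

Step 16
Reactants: 27 5-(benzyloxy)-2-{(2R)-2-[5-(benzyloxy)-2-{(1S,2R)-2-[2,3-bis(benzyloxy)-4-methoxyphenyl]-3-[3-(benzyloxy)phenoxy]-1-hydroxypropyl}-3-methoxyphenyl]-3-hydroxypropyl}phenol
Product: 28 (1S,2R)-1-{4-(benzyloxy)-2-[(3R)-7-(benzyloxy)chroman-3-yl]-6-methoxyphenyl}-2-[2,3-bis(benzyloxy)-4-methoxyphenyl]-3-[3-(benzyloxy)phenoxy]propan-1-ol
Conditions: PPh3, DIAD (1.3 equiv each), THF (0.02 M), 0 °C to rt
Reagents that add atoms: none
Why: Mitsunobu cycloetherification, in which the primary alcohol is activated in preference to the hindered secondary benzylic one and is displaced by the neighbouring phenoxide in a 6-exo-tet closure that forms ring E without touching lower C3.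

Step 17
Reactants: 28 (1S,2R)-1-{4-(benzyloxy)-2-[(3R)-7-(benzyloxy)chroman-3-yl]-6-methoxyphenyl}-2-[2,3-bis(benzyloxy)-4-methoxyphenyl]-3-[3-(benzyloxy)phenoxy]propan-1-ol
Product: 29 (3R,4S)-7-(benzyloxy)-4-{4-(benzyloxy)-2-[(3R)-7-(benzyloxy)chroman-3-yl]-6-methoxyphenyl}-3-[2,3-bis(benzyloxy)-4-methoxyphenyl]chromane
Conditions: TsOH·H2O (10 mol%), CH2Cl2/(CF3)2CHOH (4:1), 0 °C
Reagents that add atoms: none
Why: Dehydrative intramolecular Friedel–Crafts alkylation, in which the acid ionises the carbinol to a 2,4-dialkoxybenzylic cation, ring A attacks through its position para to the benzyloxy group to close ring C, and C4 forms trans to the C3 aryl group because the half-chair transition state keeps both aryl groups pseudo-equatorial, so the original carbinol configuration does not matter.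

Step 18
Reactants: 29 (3R,4S)-7-(benzyloxy)-4-{4-(benzyloxy)-2-[(3R)-7-(benzyloxy)chroman-3-yl]-6-methoxyphenyl}-3-[2,3-bis(benzyloxy)-4-methoxyphenyl]chromane
Product: 30 (3R,4S)-3-(2,3-dihydroxy-4-methoxyphenyl)-4-{4-hydroxy-2-[(3R)-7-hydroxychroman-3-yl]-6-methoxyphenyl}chroman-7-ol (target)
Conditions: H2 (1 atm), Pd/C (10% Pd), degassed THF/MeOH, rt
Reagents that add atoms: none
Why: Hydrogenolysis of the six benzyl aryl ethers over Pd/C; the chroman C–O bonds are not benzylic and the stereocentres carry no heteroatom, so neither is affected.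

**Compound list**

1 | 3-methoxy-2-(trimethylsilyl)phenyl trifluoromethanesulfonate | COc1cccc(OS(=O)(=O)C(F)(F)F)c1[Si](C)(C)C | starting material
2 | 3-methoxy-5-(4,4,5,5-tetramethyl-1,3,2-dioxaborolan-2-yl)-2-(trimethylsilyl)phenyl trifluoromethanesulfonate | COc1cc(B2OC(C)(C)C(C)(C)O2)cc(OS(=O)(=O)C(F)(F)F)c1[Si](C)(C)C | intermediate
3 | 5-hydroxy-3-methoxy-2-(trimethylsilyl)phenyl trifluoromethanesulfonate | COc1cc(O)cc(OS(=O)(=O)C(F)(F)F)c1[Si](C)(C)C | intermediate
4 | 5-(benzyloxy)-3-methoxy-2-(trimethylsilyl)phenyl trifluoromethanesulfonate | COc1cc(OCc2ccccc2)cc(OS(=O)(=O)C(F)(F)F)c1[Si](C)(C)C | intermediate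
5 | 2,3-dihydroxy-4-methoxybenzaldehyde | COc1ccc(C=O)c(O)c1O | starting material
6 | 2,3-bis(benzyloxy)-4-methoxybenzaldehyde | COc1ccc(C=O)c(OCc2ccccc2)c1OCc1ccccc1 | intermediate
7 | 1,2-bis(benzyloxy)-3-methoxy-4-[2-(methylsulfanyl)-2-(methylsulfinyl)ethenyl]benzene | COc1ccc(C=C(SC)S(C)=O)c(OCc2ccccc2)c1OCc1ccccc1 | intermediate
8 | methyl [2,3-bis(benzyloxy)-4-methoxyphenyl]acetate | COC(=O)Cc1ccc(OC)c(OCc2ccccc2)c1OCc1ccccc1 | intermediate
9 | methyl 2-[2,3-bis(benzyloxy)-4-methoxyphenyl]prop-2-enoate | COC(=O)C(=C)c1ccc(OC)c(OCc2ccccc2)c1OCc1ccccc1 | intermediate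
10 | 3-(benzyloxy)phenol | Oc1cccc(OCc2ccccc2)c1 | starting material
11 | methyl 2-[2,3-bis(benzyloxy)-4-methoxyphenyl]-3-[3-(benzyloxy)phenoxy]propanoate (racemic) | COC(=O)C(COc1cccc(OCc2ccccc2)c1)c1ccc(OC)c(OCc2ccccc2)c1OCc1ccccc1 | intermediate
12 | 2-[2,3-bis(benzyloxy)-4-methoxyphenyl]-3-[3-(benzyloxy)phenoxy]propanoic acid (racemic) | OC(=O)C(COc1cccc(OCc2ccccc2)c1)c1ccc(OC)c(OCc2ccccc2)c1OCc1ccccc1 | intermediate
13 | 4-(benzyloxy)-2-hydroxybenzaldehyde | O=Cc1ccc(OCc2ccccc2)cc1O | starting material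
14 | 2-(allyloxy)-4-(benzyloxy)benzaldehyde | C=CCOc1cc(OCc2ccccc2)ccc1C=O | intermediate
15 | Meldrum's acid (2,2-dimethyl-1,3-dioxane-4,6-dione) | CC1(C)OC(=O)CC(=O)O1 | starting material
16 | 5-[2-(allyloxy)-4-(benzyloxy)benzylidene]-2,2-dimethyl-1,3-dioxane-4,6-dione | C=CCOc1cc(OCc2ccccc2)ccc1C=C1C(=O)OC(C)(C)OC1=O | intermediate
17 | 5-[2-(allyloxy)-4-(benzyloxy)benzyl]-2,2-dimethyl-1,3-dioxane-4,6-dione | C=CCOc1cc(OCc2ccccc2)ccc1CC1C(=O)OC(C)(C)OC1=O | intermediate
18 | 2-[2-(allyloxy)-4-(benzyloxy)benzyl]-3-methoxy-3-oxopropanoic acid (racemic) | C=CCOc1cc(OCc2ccccc2)ccc1CC(C(=O)O)C(=O)OC | intermediate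
19 | 1-{2-[2,3-bis(benzyloxy)-4-methoxyphenyl]-3-[3-(benzyloxy)phenoxy]propanoyl}-1H-imidazole (racemic) | O=C(n1ccnc1)C(COc1cccc(OCc2ccccc2)c1)c1ccc(OC)c(OCc2ccccc2)c1OCc1ccccc1 | intermediate
20 | 2-[2-(allyloxy)-4-(benzyloxy)benzyl]-4-[2,3-bis(benzyloxy)-4-methoxyphenyl]-5-[3-(benzyloxy)phenoxy]-2-(methoxycarbonyl)-3-oxopentanoic acid (mixture of stereoisomers) | COC(=O)C(Cc1ccc(OCc2ccccc2)cc1OCC=C)(C(=O)O)C(=O)C(COc1cccc(OCc2ccccc2)c1)c1ccc(OC)c(OCc2ccccc2)c1OCc1ccccc1 | intermediate
21 | methyl 2-[2-(allyloxy)-4-(benzyloxy)benzyl]-4-[2,3-bis(benzyloxy)-4-methoxyphenyl]-5-[3-(benzyloxy)phenoxy]-3-oxopentanoate (mixture of stereoisomers) | COC(=O)C(Cc1ccc(OCc2ccccc2)cc1OCC=C)C(=O)C(COc1cccc(OCc2ccccc2)c1)c1ccc(OC)c(OCc2ccccc2)c1OCc1ccccc1 | intermediate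
22 | 5-(benzyloxy)-3-methoxy-1,2-didehydrobenzene (aryne) | COC1=CC(OCc2ccccc2)=CC#C1 | intermediate
23 | methyl 3-[2-(allyloxy)-4-(benzyloxy)phenyl]-2-[5-(benzyloxy)-2-{2-[2,3-bis(benzyloxy)-4-methoxyphenyl]-3-[3-(benzyloxy)phenoxy]propanoyl}-3-methoxyphenyl]propanoate (mixture of stereoisomers) | COC(=O)C(Cc1ccc(OCc2ccccc2)cc1OCC=C)c1cc(OCc2ccccc2)cc(OC)c1C(=O)C(COc1cccc(OCc2ccccc2)c1)c1ccc(OC)c(OCc2ccccc2)c1OCc1ccccc1 | intermediate
24 | methyl 3-[2-(allyloxy)-4-(benzyloxy)phenyl]-2-[5-(benzyloxy)-2-{(1S,2R)-2-[2,3-bis(benzyloxy)-4-methoxyphenyl]-3-[3-(benzyloxy)phenoxy]-1-hydroxypropyl}-3-methoxyphenyl]propanoate (epimers at the ester α-carbon) | COC(=O)C(Cc1ccc(OCc2ccccc2)cc1OCC=C)c1cc(OCc2ccccc2)cc(OC)c1[C@@H](O)[C@@H](COc1cccc(OCc2ccccc2)c1)c1ccc(OC)c(OCc2ccccc2)c1OCc1ccccc1 | intermediate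
25 | (1S)-4-[2-(allyloxy)-4-(benzyloxy)benzyl]-6-(benzyloxy)-1-{(1R)-1-[2,3-bis(benzyloxy)-4-methoxyphenyl]-2-[3-(benzyloxy)phenoxy]ethyl}-8-methoxyisochroman-3-one (C4 epimers) | COc1cc(OCc2ccccc2)cc2c1[C@H]([C@@H](COc1cccc(OCc3ccccc3)c1)c1ccc(OC)c(OCc3ccccc3)c1OCc1ccccc1)OC(=O)C2Cc1ccc(OCc2ccccc2)cc1OCC=C | intermediate
26 | (2R)-3-[2-(allyloxy)-4-(benzyloxy)phenyl]-2-[5-(benzyloxy)-2-{(1S,2R)-2-[2,3-bis(benzyloxy)-4-methoxyphenyl]-3-[3-(benzyloxy)phenoxy]-1-hydroxypropyl}-3-methoxyphenyl]propan-1-ol | C=CCOc1cc(OCc2ccccc2)ccc1C[C@@H](CO)c1cc(OCc2ccccc2)cc(OC)c1[C@@H](O)[C@@H](COc1cccc(OCc2ccccc2)c1)c1ccc(OC)c(OCc2ccccc2)c1OCc1ccccc1 | intermediate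
27 | 5-(benzyloxy)-2-{(2R)-2-[5-(benzyloxy)-2-{(1S,2R)-2-[2,3-bis(benzyloxy)-4-methoxyphenyl]-3-[3-(benzyloxy)phenoxy]-1-hydroxypropyl}-3-methoxyphenyl]-3-hydroxypropyl}phenol | Oc1cc(OCc2ccccc2)ccc1C[C@@H](CO)c1cc(OCc2ccccc2)cc(OC)c1[C@@H](O)[C@@H](COc1cccc(OCc2ccccc2)c1)c1ccc(OC)c(OCc2ccccc2)c1OCc1ccccc1 | intermediate
28 | (1S,2R)-1-{4-(benzyloxy)-2-[(3R)-7-(benzyloxy)chroman-3-yl]-6-methoxyphenyl}-2-[2,3-bis(benzyloxy)-4-methoxyphenyl]-3-[3-(benzyloxy)phenoxy]propan-1-ol | O1C[C@H](Cc2ccc(OCc3ccccc3)cc21)c1cc(OCc2ccccc2)cc(OC)c1[C@@H](O)[C@@H](COc1cccc(OCc2ccccc2)c1)c1ccc(OC)c(OCc2ccccc2)c1OCc1ccccc1 | intermediate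
29 | (3R,4S)-7-(benzyloxy)-4-{4-(benzyloxy)-2-[(3R)-7-(benzyloxy)chroman-3-yl]-6-methoxyphenyl}-3-[2,3-bis(benzyloxy)-4-methoxyphenyl]chromane | COc1ccc([C@@H]2COc3cc(OCc4ccccc4)ccc3[C@H]2c2c(OC)cc(OCc3ccccc3)cc2[C@@H]2COc3cc(OCc4ccccc4)ccc3C2)c(OCc2ccccc2)c1OCc1ccccc1 | intermediate
30 | (3R,4S)-3-(2,3-dihydroxy-4-methoxyphenyl)-4-{4-hydroxy-2-[(3R)-7-hydroxychroman-3-yl]-6-methoxyphenyl}chroman-7-ol | COc1ccc([C@@H]2COc3cc(O)ccc3[C@H]2c2c(OC)cc(O)cc2[C@@H]2COc3cc(O)ccc3C2)c(O)c1O | target

**Totals**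

Total step count: 18. Longest linear sequence: 13 steps (steps 3–7 and 11–18, from 5 to 30).

**Steps most likely to fail, with fallbacks**

Step 12. The fully substituted enolate carbon of 21 may add to the aryne too slowly, so that simple α-arylation without C–C cleavage, O-arylation or self-consumption of the aryne take over. The insertion product may also lose the ring-A phenoxide by β-elimination under fluoride at 80 °C. The fallback introduces the ring-F benzyl group after the insertion; it sets out from imidazolide 19 and returns at 25. Compound 19 is condensed with potassium methyl malonate (KO2CCH2CO2Me, MgCl2, Et3N, MeCN; decarboxylative Claisen) to give the unbranched ketoester methyl 4-[2,3-bis(benzyloxy)-4-methoxyphenyl]-5-[3-(benzyloxy)phenoxy]-3-oxopentanoate F1. The aryne from 4 inserts into F1 (CsF, MeCN, 80 °C), now at an unhindered methylene, to give the ortho-acyl arylacetate F2. Reduction and lactonisation as in step 13 give the hydroxy ester F3 and then the C4-unsubstituted isochromanone F4. Aldehyde 14 is reduced (NaBH4, MeOH) to [2-(allyloxy)-4-(benzyloxy)phenyl]methanol F5 and converted (PBr3, Et2O, 0 °C, used at once) into 2-(allyloxy)-4-(benzyloxy)benzyl bromide F6. F6 alkylates the enolate of F4 (LiN(SiMe3)2, THF, −78 °C) at the lactone α-carbon to give 25.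

Step 13. Hydride transfer to the twisted, doubly ortho-substituted aryl ketone may be slow, and enolisation may not keep pace with reduction, so that facial control at the carbonyl does not become control at upper C3. The fallback gives up catalyst control at the ketone and resolves through the second reduction; it sets out from 23 and returns at 26. NaBH4 (MeOH/THF, 0 °C) reduces the ketone under Felkin–Anh control and should give 24 together with its upper-unit mirror-image hydroxy ester F7. DBU closes both to 25 and the mirror-image-upper lactone F8. Step 14 then fixes lower C3 as (R) in both, so the products are diastereomers, 26 and the diol F9, which are separated by chromatography. Compound 26 goes on, at the cost of half the material.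

Step 14. The catalyst's preference may be mismatched with the resident upper stereocentres, or reduction may outrun epimerisation of the lactone α-carbon, giving poor control at lower C3; isomerisation of the allyl ether by the metal hydride is a lesser risk. The fallback uses equilibration and separation of diastereomers followed by a stoichiometric hydride; it sets out from 25 and returns at 26. The two C4 epimers of 25 are diastereomers: they are equilibrated with DBU (toluene, rt), the (1S,4R)-lactone F10 is separated by chromatography and the other epimer is returned to the equilibration. F10 is then reduced with LiBH4 (THF, 0 °C), which is fast and only weakly basic, to give 26.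

**Further compounds**

F1 | step 12 | methyl 4-[2,3-bis(benzyloxy)-4-methoxyphenyl]-5-[3-(benzyloxy)phenoxy]-3-oxopentanoate (racemic) | COC(=O)CC(=O)C(COc1cccc(OCc2ccccc2)c1)c1ccc(OC)c(OCc2ccccc2)c1OCc1ccccc1
F2 | step 12 | methyl [5-(benzyloxy)-2-{2-[2,3-bis(benzyloxy)-4-methoxyphenyl]-3-[3-(benzyloxy)phenoxy]propanoyl}-3-methoxyphenyl]acetate (racemic) | COC(=O)Cc1cc(OCc2ccccc2)cc(OC)c1C(=O)C(COc1cccc(OCc2ccccc2)c1)c1ccc(OC)c(OCc2ccccc2)c1OCc1ccccc1
F3 | step 12 | methyl [5-(benzyloxy)-2-{(1S,2R)-2-[2,3-bis(benzyloxy)-4-methoxyphenyl]-3-[3-(benzyloxy)phenoxy]-1-hydroxypropyl}-3-methoxyphenyl]acetate | COC(=O)Cc1cc(OCc2ccccc2)cc(OC)c1[C@@H](O)[C@@H](COc1cccc(OCc2ccccc2)c1)c1ccc(OC)c(OCc2ccccc2)c1OCc1ccccc1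
F4 | step 12 | (1S)-6-(benzyloxy)-1-{(1R)-1-[2,3-bis(benzyloxy)-4-methoxyphenyl]-2-[3-(benzyloxy)phenoxy]ethyl}-8-methoxyisochroman-3-one | COc1cc(OCc2ccccc2)cc2c1[C@H]([C@@H](COc1cccc(OCc3ccccc3)c1)c1ccc(OC)c(OCc3ccccc3)c1OCc1ccccc1)OC(=O)C2
F5 | step 12 | [2-(allyloxy)-4-(benzyloxy)phenyl]methanol | C=CCOc1cc(OCc2ccccc2)ccc1CO
F6 | step 12 | 2-(allyloxy)-4-(benzyloxy)benzyl bromide | C=CCOc1cc(OCc2ccccc2)ccc1CBr
F7 | step 13 | methyl 3-[2-(allyloxy)-4-(benzyloxy)phenyl]-2-[5-(benzyloxy)-2-{(1R,2S)-2-[2,3-bis(benzyloxy)-4-methoxyphenyl]-3-[3-(benzyloxy)phenoxy]-1-hydroxypropyl}-3-methoxyphenyl]propanoate (epimers at the ester α-carbon) | COC(=O)C(Cc1ccc(OCc2ccccc2)cc1OCC=C)c1cc(OCc2ccccc2)cc(OC)c1[C@H](O)[C@H](COc1cccc(OCc2ccccc2)c1)c1ccc(OC)c(OCc2ccccc2)c1OCc1ccccc1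
F8 | step 13 | (1R)-4-[2-(allyloxy)-4-(benzyloxy)benzyl]-6-(benzyloxy)-1-{(1S)-1-[2,3-bis(benzyloxy)-4-methoxyphenyl]-2-[3-(benzyloxy)phenoxy]ethyl}-8-methoxyisochroman-3-one (C4 epimers) | COc1cc(OCc2ccccc2)cc2c1[C@@H]([C@H](COc1cccc(OCc3ccccc3)c1)c1ccc(OC)c(OCc3ccccc3)c1OCc1ccccc1)OC(=O)C2Cc1ccc(OCc2ccccc2)cc1OCC=C
F9 | step 13 | (2R)-3-[2-(allyloxy)-4-(benzyloxy)phenyl]-2-[5-(benzyloxy)-2-{(1R,2S)-2-[2,3-bis(benzyloxy)-4-methoxyphenyl]-3-[3-(benzyloxy)phenoxy]-1-hydroxypropyl}-3-methoxyphenyl]propan-1-ol | C=CCOc1cc(OCc2ccccc2)ccc1C[C@@H](CO)c1cc(OCc2ccccc2)cc(OC)c1[C@H](O)[C@H](COc1cccc(OCc2ccccc2)c1)c1ccc(OC)c(OCc2ccccc2)c1OCc1ccccc1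
F10 | step 14 | (1S,4R)-4-[2-(allyloxy)-4-(benzyloxy)benzyl]-6-(benzyloxy)-1-{(1R)-1-[2,3-bis(benzyloxy)-4-methoxyphenyl]-2-[3-(benzyloxy)phenoxy]ethyl}-8-methoxyisochroman-3-one | COc1cc(OCc2ccccc2)cc2c1[C@H]([C@@H](COc1cccc(OCc3ccccc3)c1)c1ccc(OC)c(OCc3ccccc3)c1OCc1ccccc1)OC(=O)[C@@H]2Cc1ccc(OCc2ccccc2)cc1OCC=C
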